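**Retrosynthetic overview**
1. Feature: number the eleven-membered carbocycle C1 (acetoxy carbon), C2=C3(Me), C4 (aroyloxy carbon), C5, C6=C7(Me), C8–C10, C11 (CMe2). Atoms C2=C3–C4–C5–C6=C7 form a 1,5-diene, so a retro-[3,3] shift (break C4–C5, make C2–C7) contracts the ring to the cycloheptane C7–C8–C9–C10–C11–C1–C2.
2. Endgame: both esters come from orthogonal ethers (O1 TBS, O4 PMB). The C7 methyl comes from enol triflate 21, which stores the enolate geometry of the anionic oxy-Cope rearrangement of cycloheptanol 18.
3. Compound 18: the E enol ether comes from an E vinyl iodide (alkyne carboalumination, then copper C–O coupling). The C7 vinyl carbinol comes from O1-directed epoxidation of an exocyclic methylene and sulfonium ylide homologation, which puts O7 anti and the vinyl group cis to the C2 side chain.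
4. C1/C2: anti opening of vinyl epoxide 7 at allylic C2 by an alkynylalane. Absolute configuration comes from catalytic asymmetric epoxidation of 4,4-dimethylcyclohept-2-enone 5.
5. Ring order: six-membered ring (3-methylcyclohexenone), then the seven-membered ring by one-carbon Saegusa expansion (step 3), then the eleven-membered ring by four-carbon oxy-Cope expansion (step 12).

Key step: step 12

Target numbering (C1–C11 as above) is used for all intermediates.
Assumption: of the two pseudoenantiomeric 9-amino-9-deoxy-epi-cinchona catalysts (quinine- or quinidine-derived), the one that delivers the (C1 S, C2 S) epoxide 6 is used. The sense of induction is to be verified on 6 before the route is carried on.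

Step 1
Reactants: 1 3-methylcyclohex-2-en-1-one
Product: 2 (3,3-dimethylcyclohex-1-en-1-yl)oxytrimethylsilane
Conditions: MeMgBr, CuBr·SMe2 (5 mol %), TMSCl, DMPU, THF, −78 °C; Et3N, pentane/aq NaHCO3
Reagents that add atoms: methylmagnesium bromide, C[Mg]Br; chlorotrimethylsilane, C[Si](C)(C)Cl
Why: TMSCl-accelerated copper-catalysed conjugate addition builds the quaternary carbon (future C11) and traps the enolate regiospecifically as the silyl enol ether on the gem-dimethyl side, an isomer that direct enolisation of 3,3-dimethylcyclohexanone would not give.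

Step 2
Reactants: 2 (3,3-dimethylcyclohex-1-en-1-yl)oxytrimethylsilane
Product: 3 rac-5,5-dimethyl-1-(trimethylsilyloxy)bicyclo[4.1.0]heptane
Conditions: Et2Zn, CH2I2, Et2O, 0 °C → rt; pyridine, aq NaHCO3
Reagents that add atoms: diiodomethane, ICI
Why: The Simmons–Smith cyclopropanation (Furukawa variant) is fastest on electron-rich silyl enol ethers and adds the methylene that becomes C2; the racemic stereocentres are erased in step 3.

Step 3
Reactants: 3 rac-5,5-dimethyl-1-(trimethylsilyloxy)bicyclo[4.1.0]heptane
Product: 5 4,4-dimethylcyclohept-2-en-1-one, via β-chloro ketone 4 (not isolated)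
Conditions: FeCl3, DMF, 0 °C → rt; crude 4: NaOAc, MeOH, reflux
Reagents that add atoms: iron trichloride, Cl[Fe](Cl)Cl (its chlorine sits in 4 only and is lost again on the way to 5)
Why: In the Ito–Saegusa ring expansion, one-electron oxidation cleaves the internal cyclopropane bond to the secondary radical, chlorine transfer gives 4, and acetate-induced E1cB loss of HCl gives the conjugated cycloheptenone with C7 as carbonyl and C2=C1 next to C11.

Step 4
Reactants: 5 4,4-dimethylcyclohept-2-en-1-one
Product: 6 (1S,7S)-6,6-dimethyl-8-oxabicyclo[5.1.0]octan-2-one (C1 S and C2 S in target numbering)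
Conditions: H2O2 (30 % aq), 9-amino-9-deoxy-epi-cinchona alkaloid bis(trifluoroacetate) (10 mol %), dioxane, 35 °C
Reagents that add atoms: hydrogen peroxide, OO
Why: In this iminium-catalysed asymmetric Weitz–Scheffer epoxidation of a cyclic enone, the chiral primary ammonium salt condenses with the unhindered C7 ketone and steers hydroperoxide attack at C1 to one face, and ring closure gives the cis-fused oxirane that sets the C1–O configuration kept to the end.

Step 5
Reactants: 6 (1S,7S)-6,6-dimethyl-8-oxabicyclo[5.1.0]octan-2-one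
Product: 7 (1S,7R)-2,2-dimethyl-6-methylidene-8-oxabicyclo[5.1.0]octane
Conditions: Ph3PCH3Br, KOt-Bu, THF, 0 °C → rt
Reagents that add atoms: methyltriphenylphosphonium bromide, C[P+](c1ccccc1)(c1ccccc1)c1ccccc1.[Br-]
Why: Wittig methylenation of an α,β-epoxy ketone with the non-stabilised ylide is fast, leaves the oxirane and both stereocentres untouched (the C2 descriptor changes by priority only), adds C6 and makes C2 an allylic epoxide carbon.

Step 6
Reactants: 7 (1S,7R)-2,2-dimethyl-6-methylidene-8-oxabicyclo[5.1.0]octane; 8 ethynyltrimethylsilane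
Product: 10 (1R,7R)-7-ethynyl-2,2-dimethyl-6-methylidenecycloheptan-1-ol (C1 R and C2 R), via C-silyl alkyne 9 (not isolated)
Conditions: 8, n-BuLi, toluene/hexane, 0 °C; Et2AlCl; then 7, 0 °C → rt; aq potassium sodium tartrate; crude 9: K2CO3, MeOH, rt
Reagents that add atoms: none
Why: In this trans opening of a vinyl epoxide by an alkynylalane, aluminium activates the oxirane and the alkynyl group attacks allylic C2 with inversion because C1 is neopentyl and shielded by C11, which sets C2 anti to O1, and methanolysis then removes the C-silyl group.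

Step 7
Reactants: 10 (1R,7R)-7-ethynyl-2,2-dimethyl-6-methylidenecycloheptan-1-ol
Product: 12 (1R,7R)-7-[(E)-1-iodoprop-1-en-2-yl]-2,2-dimethyl-6-methylidenecycloheptan-1-ol, via alkenylalane 11 (not isolated)
Conditions: AlMe3 (3.5 equiv), Cp2ZrCl2 (0.3 equiv), CH2Cl2, 0 °C → rt; then I2, THF, −30 → 0 °C
Reagents that add atoms: trimethylaluminium, C[Al](C)C; iodine, II
Why: Negishi zirconium-catalysed carboalumination adds methyl (to internal C3) and aluminium (to C4) syn across the terminal alkyne of a homopropargylic alkoxide, and iodinolysis with retention gives the E iodide, the mixture being kept at or below room temperature so that chelation-driven isomerisation of 11 does not set in.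

Step 8
Reactants: 12 (1R,7R)-7-[(E)-1-iodoprop-1-en-2-yl]-2,2-dimethyl-6-methylidenecycloheptan-1-ol
Product: 13 (3R,4R,5R)-4-[(E)-1-iodoprop-1-en-2-yl]-6,6-dimethyl-1-oxaspiro[2.6]nonan-5-ol (C7 R, C2 R, C1 R)
Conditions: VO(acac)2 (5 mol %), t-BuOOH (decane), CH2Cl2, 0 °C → rt
Reagents that add atoms: tert-butyl hydroperoxide, CC(C)(C)OO
Why: In this vanadium-catalysed hydroxyl-directed epoxidation of a homoallylic alcohol, the O1-bound peroxovanadate delivers oxygen to the exocyclic alkene on the face syn to O1 and anti to the C2 side chain, which sets C7 with C6 cis to C3, while the electron-poor iodoalkene stays inert.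

Step 9
Reactants: 13 (3R,4R,5R)-4-[(E)-1-iodoprop-1-en-2-yl]-6,6-dimethyl-1-oxaspiro[2.6]nonan-5-ol
Product: 15 O1 tert-butyldimethylsilyl ether of 13, via potassium alkoxide 14 (not isolated)
Conditions: KH, THF, 0 °C; TBSCl, 0 °C → rt
Reagents that add atoms: tert-butyldimethylsilyl chloride, CC(C)(C)[Si](C)(C)Cl; potassium hydride, [H-].[K+] (potassium of 14 only)
Why: O-silylation of the preformed potassium alkoxide overcomes the hindrance at neopentyl O1 without a Lewis acid that could rearrange the 2,2-disubstituted oxirane, and cyclisation of 14 onto the epoxide would need a disfavoured 4-exo or 5-endo opening.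

Step 10
Reactants: 15 O1 tert-butyldimethylsilyl ether of 13
Product: 16 (1S,2R,3R)-3-(tert-butyldimethylsilyloxy)-2-[(E)-1-iodoprop-1-en-2-yl]-4,4-dimethyl-1-vinylcycloheptan-1-ol (C7 S, C2 R, C1 R)
Conditions: Me3SI (5 equiv), n-BuLi (4.8 equiv), THF, −10 °C; then 15, −10 °C → rt
Reagents that add atoms: trimethylsulfonium iodide, C[S+](C)C.[I-]
Why: In this one-carbon homologation of a terminal epoxide to an allylic alcohol with excess dimethylsulfonium methylide, the ylide opens the oxirane at C6, a second equivalent deprotonates the sulfonium adduct and intramolecular elimination of Me2S gives C5=C6, with C7 keeping its configuration because its C–O bond is never broken.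

Step 11
Reactants: 16 (1S,2R,3R)-3-(tert-butyldimethylsilyloxy)-2-[(E)-1-iodoprop-1-en-2-yl]-4,4-dimethyl-1-vinylcycloheptan-1-ol; 17 4-methoxybenzyl alcohol
Product: 18 (1S,2R,3R)-3-(tert-butyldimethylsilyloxy)-2-[(E)-1-(4-methoxybenzyloxy)prop-1-en-2-yl]-4,4-dimethyl-1-vinylcycloheptan-1-ol
Conditions: 17 (2 equiv), CuI (10 mol %), 3,4,7,8-tetramethyl-1,10-phenanthroline (20 mol %), Cs2CO3, toluene, 80 °C; filtration through basic alumina
Reagents that add atoms: none
Why: Copper-catalysed Ullmann-type C–O coupling of a vinyl iodide with a primary alcohol proceeds with retention of alkene geometry, so the E iodide gives the E enol ether, and the hindered tertiary C7 hydroxyl cannot compete because iodine lies trans to C2 and ring closure onto C4 is geometrically excluded.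

Step 12
Reactants: 18 (1S,2R,3R)-3-(tert-butyldimethylsilyloxy)-2-[(E)-1-(4-methoxybenzyloxy)prop-1-en-2-yl]-4,4-dimethyl-1-vinylcycloheptan-1-ol
Product: 21 (1R,2Z,4R)-1-(tert-butyldimethylsilyloxy)-4-(4-methoxybenzyloxy)-3,11,11-trimethylcycloundeca-2,6-dien-7-yl triflate (OTf cis to C5 and C8 trans to C5; 6Z by CIP), via potassium alkoxide 19 (not isolated), via potassium enolate 20 (not isolated)
Conditions: KH (3 equiv), 18-crown-6, THF, 0 → 25 °C; then PhNTf2, −78 → 0 °C; aq NH4Cl
Reagents that add atoms: N-phenylbis(trifluoromethanesulfonimide), O=S(=O)(N(c1ccccc1)S(=O)(=O)C(F)(F)F)C(F)(F)F; potassium hydride, [H-].[K+] (potassium of 19 and 20 only)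
Why: KH with 18-crown-6 turns 18 into the poorly ion-paired C7 alkoxide 19, whose oxygen lone pairs weaken the C2–C7 bond so that the 1,5-diene C5=C6–C7–C2–C3=C4 undergoes a concerted [3,3] shift near room temperature: C4–C5 forms, C2–C7 breaks, C2=C3 and the C6=C7 enolate 20 appear, and PhNTf2 sulfonylates the enolate oxygen before proton transfer can move or isomerise it. The closest known reaction type is the anionic oxy-Cope four-carbon ring expansion of 1,2-dialkenylcycloalkanols with in situ capture of the regiodefined enolate. The eleven-membered ring is closed by ring expansion and not end to end: the side-chain termini C4 and C5 bond across a six-centre chair while the bond shared with the seven-membered ring is cut in the same event. Since the two alkenyl groups are cis on the cycloheptane, a chair can hold only one of the ring bonds C7–C8 and C2–C1 equatorial; the productive chair has C8 equatorial with the alkoxide axial (C5 trans to C8, the later E C6=C7) and C1 axial (C1 cis to C4, Z C2=C3), and it should be preferred because its partner forces C8 into a 1,3-diaxial contact with the C3 methyl group and eclipses C1 with the same methyl. C4, the only new stereocentre, is fixed by chirality transfer from C7 (S) and C2 (R): in that chair the E enol ether keeps OPMB equatorial and C5 reaches the C4 face that gives 4R, whereas C1 is a spectator. The step therefore needs chair over boat, one chair over the other and O- over C-sulfonylation; the first two rest on the cis fusion and the C3 methyl and remain a prediction, the last on the hard crown-complexed potassium enolate.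

Step 13
Reactants: 21 eleven-membered enol triflate
Product: 22 tert-butyl{[(1R,2Z,4R,6E)-4-(4-methoxybenzyloxy)-3,7,11,11-tetramethylcycloundeca-2,6-dien-1-yl]oxy}dimethylsilane
Conditions: MeMgBr, Fe(acac)3 (10 mol %), THF/NMP, −30 → 0 °C
Reagents that add atoms: methylmagnesium bromide, C[Mg]Br
Why: Iron-catalysed cross-coupling of an alkenyl triflate with a methyl Grignard reagent is fast at low temperature and stereoretentive, so methyl takes the place of OTf and C6=C7 becomes E while both ethers are inert.

Step 14
Reactants: 22 silyl PMB diether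
Product: 23 (1R,2Z,4R,6E)-1-(tert-butyldimethylsilyloxy)-3,7,11,11-tetramethylcycloundeca-2,6-dien-4-ol
Conditions: DDQ (1.2 equiv), CH2Cl2/pH 7 buffer, 0 °C
Reagents that add atoms: none
Why: Oxidative PMB cleavage (benzylic hydride abstraction by DDQ, then hydrolysis of the oxocarbenium ion) frees O4 only, does not involve the C4–O bond, and leaves the silyl ether and the isolated alkenes intact when run buffered and cold.

Step 15
Reactants: 23 C4 alcohol; 24 4-acetoxybenzoic acid
Product: 25 (1R,2Z,4R,6E)-1-(tert-butyldimethylsilyloxy)-3,7,11,11-tetramethylcycloundeca-2,6-dien-4-yl 4-acetoxybenzoate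
Conditions: 24, DCC, DMAP (cat.), CH2Cl2, 0 °C → rt
Reagents that add atoms: none
Why: Steglich esterification acylates O4 through the activated acid without touching the C4–O bond, so 4R is retained, and the phenol stays masked as its acetate.

Step 16
Reactants: 25 silyl ether aroate
Product: 26 (1R,2Z,4R,6E)-1-hydroxy-3,7,11,11-tetramethylcycloundeca-2,6-dien-4-yl 4-acetoxybenzoate
Conditions: HF·pyridine, pyridine/THF, 0 °C → rt
Reagents that add atoms: none
Why: Fluoride-driven desilylation in a pyridine-buffered medium removes the hindered TBS group while both esters and the acid-sensitive 1,5-diene survive and C1 is not involved.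

Step 17
Reactants: 26 C1 alcohol
Product: 27 (1R,2Z,4R,6E)-1-acetoxy-3,7,11,11-tetramethylcycloundeca-2,6-dien-4-yl 4-acetoxybenzoate
Conditions: Ac2O, DMAP, pyridine, rt → 40 °C
Reagents that add atoms: acetic anhydride, CC(=O)OC(C)=O
Why: DMAP-catalysed acetylation through the N-acetylpyridinium ion reaches even the neopentyl allylic O1 and retains 1R because only the O–H bond is exchanged.

Step 18
Reactants: 27 diacetate
Product: 28 (1R,2Z,4R,6E)-1-acetoxy-3,7,11,11-tetramethylcycloundeca-2,6-dien-4-yl 4-hydroxybenzoate (target)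
Conditions: NH4OAc, MeOH/H2O (4:1), rt
Reagents that add atoms: none
Why: In this chemoselective transesterification, the aryl acetate with its phenoxide leaving group is far more electrophilic than the hindered secondary acetate and the conjugated benzoate, so near-neutral ammonium acetate in aqueous methanol cleaves only that ester.

**Compound list**
1 | 3-methylcyclohex-2-en-1-one | CC1=CC(=O)CCC1 | starting material
2 | (3,3-dimethylcyclohex-1-en-1-yl)oxytrimethylsilane | C[Si](C)(C)OC1=CC(C)(C)CCC1 | intermediate
3 | rac-5,5-dimethyl-1-(trimethylsilyloxy)bicyclo[4.1.0]heptane | C[Si](C)(C)OC12CCCC(C)(C)C1C2 | intermediate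
4 | rac-3-chloro-4,4-dimethylcycloheptan-1-one (not isolated) | O=C1CC(Cl)C(C)(C)CCC1 | intermediate
5 | 4,4-dimethylcyclohept-2-en-1-one | O=C1C=CC(C)(C)CCC1 | intermediate
6 | (1S,7S)-6,6-dimethyl-8-oxabicyclo[5.1.0]octan-2-one | O=C1CCCC(C)(C)[C@@H]2O[C@H]12 | intermediate
7 | (1S,7R)-2,2-dimethyl-6-methylidene-8-oxabicyclo[5.1.0]octane | C=C1CCCC(C)(C)[C@@H]2O[C@H]12 | intermediate
8 | ethynyltrimethylsilane | C#C[Si](C)(C)C | starting material
9 | (1R,7R)-2,2-dimethyl-6-methylidene-7-[(trimethylsilyl)ethynyl]cycloheptan-1-ol (not isolated) | C=C1CCCC(C)(C)[C@H](O)[C@H]1C#C[Si](C)(C)C | intermediate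
10 | (1R,7R)-7-ethynyl-2,2-dimethyl-6-methylidenecycloheptan-1-ol | C=C1CCCC(C)(C)[C@H](O)[C@H]1C#C | intermediate
11 | E alkenyl(dimethyl)alane, O1 dimethylaluminium alkoxide (not isolated) | C=C1CCCC(C)(C)[C@H](O[Al](C)C)[C@H]1/C(C)=C/[Al](C)C | intermediate
12 | (1R,7R)-7-[(E)-1-iodoprop-1-en-2-yl]-2,2-dimethyl-6-methylidenecycloheptan-1-ol | C=C1CCCC(C)(C)[C@H](O)[C@H]1/C(C)=C/I | intermediate
13 | (3R,4R,5R)-4-[(E)-1-iodoprop-1-en-2-yl]-6,6-dimethyl-1-oxaspiro[2.6]nonan-5-ol | C1O[C@@]12CCCC(C)(C)[C@H](O)[C@H]2/C(C)=C/I | intermediate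
14 | potassium O1 alkoxide of 13 (not isolated) | C1O[C@@]12CCCC(C)(C)[C@H]([O-])[C@H]2/C(C)=C/I.[K+] | intermediate
15 | O1 tert-butyldimethylsilyl ether of 13 | C1O[C@@]12CCCC(C)(C)[C@H](O[Si](C)(C)C(C)(C)C)[C@H]2/C(C)=C/I | intermediate
16 | (1S,2R,3R)-3-(tert-butyldimethylsilyloxy)-2-[(E)-1-iodoprop-1-en-2-yl]-4,4-dimethyl-1-vinylcycloheptan-1-ol | C=C[C@@]1(O)CCCC(C)(C)[C@H](O[Si](C)(C)C(C)(C)C)[C@H]1/C(C)=C/I | intermediate
17 | 4-methoxybenzyl alcohol | OCc1ccc(OC)cc1 | starting material
18 | (1S,2R,3R)-3-(tert-butyldimethylsilyloxy)-2-[(E)-1-(4-methoxybenzyloxy)prop-1-en-2-yl]-4,4-dimethyl-1-vinylcycloheptan-1-ol (key-step precursor) | C=C[C@@]1(O)CCCC(C)(C)[C@H](O[Si](C)(C)C(C)(C)C)[C@H]1/C(C)=C/OCc2ccc(OC)cc2 | intermediate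
19 | potassium C7 alkoxide of 18 (not isolated) | C=C[C@@]1([O-])CCCC(C)(C)[C@H](O[Si](C)(C)C(C)(C)C)[C@H]1/C(C)=C/OCc2ccc(OC)cc2.[K+] | intermediate
20 | ring-expanded potassium C6=C7 enolate, O cis to C5 (not isolated) | CC(C)(C)[Si](C)(C)O[C@@H]1/C=C(/C)[C@H](OCc2ccc(OC)cc2)C/C=C(\[O-])CCCC1(C)C.[K+] | intermediate
21 | eleven-membered C7 enol triflate (1R,2Z,4R; OTf cis to C5) (key-step product) | CC(C)(C)[Si](C)(C)O[C@@H]1/C=C(/C)[C@H](OCc2ccc(OC)cc2)C/C=C(\OS(=O)(=O)C(F)(F)F)CCCC1(C)C | intermediate
22 | tert-butyl{[(1R,2Z,4R,6E)-4-(4-methoxybenzyloxy)-3,7,11,11-tetramethylcycloundeca-2,6-dien-1-yl]oxy}dimethylsilane | CC(C)(C)[Si](C)(C)O[C@@H]1/C=C(/C)[C@H](OCc2ccc(OC)cc2)C/C=C(\C)CCCC1(C)C | intermediate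
23 | (1R,2Z,4R,6E)-1-(tert-butyldimethylsilyloxy)-3,7,11,11-tetramethylcycloundeca-2,6-dien-4-ol | CC(C)(C)[Si](C)(C)O[C@@H]1/C=C(/C)[C@H](O)C/C=C(\C)CCCC1(C)C | intermediate
24 | 4-acetoxybenzoic acid | CC(=O)Oc1ccc(C(=O)O)cc1 | starting material
25 | (1R,2Z,4R,6E)-1-(tert-butyldimethylsilyloxy)-3,7,11,11-tetramethylcycloundeca-2,6-dien-4-yl 4-acetoxybenzoate | CC(C)(C)[Si](C)(C)O[C@@H]1/C=C(/C)[C@H](OC(=O)c2ccc(OC(C)=O)cc2)C/C=C(\C)CCCC1(C)C | intermediate
26 | (1R,2Z,4R,6E)-1-hydroxy-3,7,11,11-tetramethylcycloundeca-2,6-dien-4-yl 4-acetoxybenzoate | O[C@@H]1/C=C(/C)[C@H](OC(=O)c2ccc(OC(C)=O)cc2)C/C=C(\C)CCCC1(C)C | intermediate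
27 | (1R,2Z,4R,6E)-1-acetoxy-3,7,11,11-tetramethylcycloundeca-2,6-dien-4-yl 4-acetoxybenzoate | CC(=O)O[C@@H]1/C=C(/C)[C@H](OC(=O)c2ccc(OC(C)=O)cc2)C/C=C(\C)CCCC1(C)C | intermediate
28 | (1R,2Z,4R,6E)-1-acetoxy-3,7,11,11-tetramethylcycloundeca-2,6-dien-4-yl 4-hydroxybenzoate | CC(=O)O[C@@H]1/C=C(/C)[C@H](OC(=O)c2ccc(O)cc2)C/C=C(\C)CCCC1(C)C | target

Total step count: 18. Longest linear sequence: 18 steps (from 1).

**Steps most likely to fail**

Step 12.
- The rearrangement may leak through the partner chair (C8 axial) or a boat, which would scramble both alkene geometries and C4.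
- The C7 alkoxide may also pull the silyl group over from the cis-disposed O1.
- The enolate may equilibrate before it is sulfonylated.

The fallback replaces the anionic process by a neutral one and separates rearrangement from triflation. It sets out from 18 and returns at 21. Compound 18 is silylated at O7 with N-(trimethylsilyl)imidazole (CH2Cl2, 40 °C) to the C7 trimethylsilyl ether F1. Heating in degassed decalin in base-washed glass at about 190 °C brings about the thermal siloxy-Cope ring expansion to the eleven-membered trimethylsilyl enol ether F2. MeLi (THF, 0 °C) releases the geometry-defined lithium enolate F3, which N-(5-chloropyridin-2-yl)bis(trifluoromethanesulfonimide) at −78 °C converts into 21.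

Step 4.
- Peroxide attack at the neopentyl β-carbon C1 may be slow.
- Facial discrimination on the flexible seven-membered iminium ion may be poor.

The fallback sets the configuration at C7 first and relays it. It sets out from 5 and returns at 6. Corey–Bakshi–Shibata reduction with the (S)-methyl oxazaborolidine and BH3·SMe2 (alkenyl arm as the large group) should give (R)-4,4-dimethylcyclohept-2-en-1-ol F4. VO(acac)2/t-BuOOH then epoxidises syn to the hydroxyl to give the cis-epoxy alcohol F5. Dess–Martin oxidation of F5 removes the relay centre and gives 6.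

Step 11.
- The coupling may stall on the bulky substrate.
- Carbonate at 80 °C may trigger premature rearrangement of the dienol.
- The enol ether may hydrolyse on isolation.

The fallback moves to a room-temperature oxidative coupling. It sets out from 16 and returns at 18. Miyaura borylation (B2pin2, PdCl2(PPh3)2, PPh3, KOPh, toluene, 50 °C) converts 16 with retention into the E alkenyl pinacol boronate F6. Chan–Lam–Evans etherification of F6 with excess 17 (Cu(OAc)2, Et3N, air, rt) then gives 18.

**Further compounds**
F1 | step 12 | C7 trimethylsilyl ether of 18 | C=C[C@@]1(O[Si](C)(C)C)CCCC(C)(C)[C@H](O[Si](C)(C)C(C)(C)C)[C@H]1/C(C)=C/OCc2ccc(OC)cc2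
F2 | step 12 | eleven-membered C7 trimethylsilyl enol ether (1R,2Z,4R; OSi cis to C5) | CC(C)(C)[Si](C)(C)O[C@@H]1/C=C(/C)[C@H](OCc2ccc(OC)cc2)C/C=C(\O[Si](C)(C)C)CCCC1(C)C
F3 | step 12 | lithium C6=C7 enolate | CC(C)(C)[Si](C)(C)O[C@@H]1/C=C(/C)[C@H](OCc2ccc(OC)cc2)C/C=C(\[O-])CCCC1(C)C.[Li+]
F4 | step 4 | (R)-4,4-dimethylcyclohept-2-en-1-ol | O[C@@H]1CCCC(C)(C)C=C1
F5 | step 4 | cis-2,3-epoxy-4,4-dimethylcycloheptan-1-ol (C7 R, C2 R, C1 S) | O[C@@H]1CCCC(C)(C)[C@@H]2O[C@H]12
F6 | step 11 | E alkenyl pinacol boronate corresponding to 16 | C=C[C@@]1(O)CCCC(C)(C)[C@H](O[Si](C)(C)C(C)(C)C)[C@H]1/C(C)=C/B2OC(C)(C)C(C)(C)O2
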